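**Assumptions**
- The target has no stereocentres, so "single enantiomer" has no content here. The stereochemical elements to control are the Z-alkene of the carbinol side chain and the E-enone.
- 5,7-Dihydroxycoumarin is commercially available. It can also be made from phloroglucinol, malic acid and H2SO4.

**Retrosynthetic overview**
1. The E-enone is disconnected by Claisen–Schmidt condensation into 2,4-dihydroxy-6-methoxyacetophenone bearing the side chain at C3 (acetophenone 8 in the route below) and 4-hydroxybenzaldehyde.
2. The Z-CH=CH–C(CH3)2OH side chain comes from a coumarin lactone. Double methyl addition opens the lactone, and the cis C3=C4 ring alkene becomes the Z-alkene (the proposed new step).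
3. The acetyl group is placed by an ortho-Fries rearrangement of 5-acetoxy-7-methoxycoumarin.
4. The 7-OMe comes from selective methylation of the more acidic 7-OH of 5,7-dihydroxycoumarin.
5. No ring is built. The pyranone ring is a removable template that fixes the Z geometry and is cleaved in the key step.

---

**Step 1**
Reactants: **1** 5,7-dihydroxycoumarin; **2** iodomethane
Product: **3** 5-hydroxy-7-methoxycoumarin
Conditions: MeI (1.0 equiv), K2CO3 (1.1 equiv), acetone, reflux, 6 h
Reagents that add atoms: iodomethane, CI
Why: The 7-OH is conjugated through the ring to the lactone carbonyl and is the more acidic phenol, so one equivalent of base and MeI methylates it selectively (Williamson ether synthesis). The 5-OH is less acidic, and the minor 5-OMe and dimethyl ethers are removed by chromatography. No stereocentre is involved.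

**Step 2**
Reactants: **3** 5-hydroxy-7-methoxycoumarin; **4** acetic anhydride
Product: **5** 5-acetoxy-7-methoxycoumarin
Conditions: Ac2O (1.5 equiv), pyridine, DMAP (cat.), CH2Cl2, rt, 3 h
Reagents that add atoms: acetic anhydride, CC(=O)OC(C)=O
Why: Simple phenol O-acylation prepares the substrate for the Fries rearrangement.

**Step 3**
Reactants: **5** 5-acetoxy-7-methoxycoumarin
Product: **6** 6-acetyl-5-hydroxy-7-methoxycoumarin
Conditions: BF3·OEt2 (5 equiv), neat, sealed tube, 120 °C, 3 h; aqueous NaOAc workup
Reagents that add atoms: none
Why: Fries rearrangement. The ortho site on the C4a side is blocked, so ortho acyl migration can only go to C6. At high temperature this gives the H-bond-chelated 2-hydroxyacetophenone, the thermodynamic product. The para (C8) acyl isomer is the minor by-product and is removed by chromatography. BF3 is used instead of AlCl3 so that the 7-OMe ortho to the new ketone is not cleaved.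

**Step 4**
Reactants: **6** 6-acetyl-5-hydroxy-7-methoxycoumarin; **7** methylmagnesium bromide
Product: **8** 1-[2,4-dihydroxy-3-((Z)-3-hydroxy-3-methylbut-1-en-1-yl)-6-methoxyphenyl]ethan-1-one
Conditions: MeMgBr (3 M in Et2O, 6 equiv), THF, 0 °C → 30 °C, 6 h; quench at 0 °C with pH 7 phosphate buffer; chromatography on Et3N-deactivated silica
Reagents that add atoms: methylmagnesium bromide, C[Mg]Br (two CH3 groups are retained)
Why: Proposed new method: the first MeMgBr deprotonates the chelated 5-OH and then adds to the lactone C=O. The tetrahedral alkoxide expels the aryl phenoxide and gives the Z-enone, whose geometry is fixed by the cis ring C3=C4 bond. The second MeMgBr adds 1,2 to this enone (or to its cyclic hemiketal form) to give the tertiary carbinol, so the Z-alkene passes from the ring to the chain without isomerisation. The 6-acetyl group is a magnesium-chelated phenoxide ketone, i.e. a vinylogous carboxylate flanked by two ortho oxygen substituents, so it is much less electrophilic than the lactone and survives. Because the arene is very electron-rich (o,o,p-trioxygenated), the tertiary allylic alcohol ionises readily and would cyclise to the 2,2-dimethylchromene under acid. The route therefore uses only a buffered quench and base-deactivated silica. The closest known reaction is double MeMgX addition to coumarins, which gives 2,2-dimethyl-2H-chromenes after acid treatment. Here it is applied to a free-phenol, acyl-substituted coumarin, with the ring-opened Z-carbinol isolated before cyclisation. No new stereocentre is formed.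

**Step 5**
Reactants: **8** acetophenone (the product of Step 4); **9** 4-hydroxybenzaldehyde
Product: **10** target
Conditions: **9** (1.2 equiv), 50% aq. KOH (10 equiv), EtOH, rt, N2, 48 h; acidify at 0 °C with citric acid to pH 5; chromatography
Reagents that add atoms: 4-hydroxybenzaldehyde, O=Cc1ccc(O)cc1
Why: Claisen–Schmidt aldol condensation; E geometry is set by thermodynamic E1cB dehydration of the β-hydroxy ketone. In strongly basic medium the chalcone stays as its stable polyphenolate, which disfavours oxa-Michael closure to the flavanone. The Z-alkene and the tertiary alcohol are base-stable, and mild acidification avoids chromene formation.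

---

**Compound list**
1 | 5,7-dihydroxycoumarin | O=C1C=Cc2c(O)cc(O)cc2O1 | starting material
2 | iodomethane | CI | starting material
3 | 5-hydroxy-7-methoxycoumarin | COc1cc(O)c2C=CC(=O)Oc2c1 | intermediate
4 | acetic anhydride | CC(=O)OC(C)=O | starting material
5 | 5-acetoxy-7-methoxycoumarin | COc1cc(OC(C)=O)c2C=CC(=O)Oc2c1 | intermediate
6 | 6-acetyl-5-hydroxy-7-methoxycoumarin | CC(=O)c1c(OC)cc2OC(=O)C=Cc2c1O | intermediate
7 | methylmagnesium bromide | C[Mg]Br | starting material
8 | 1-[2,4-dihydroxy-3-((Z)-3-hydroxy-3-methylbut-1-enyl)-6-methoxyphenyl]ethanone | CC(=O)c1c(OC)cc(O)c(/C=C\C(C)(C)O)c1O | intermediate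
9 | 4-hydroxybenzaldehyde | O=Cc1ccc(O)cc1 | starting material
10 | target | COc1cc(O)c(/C=C\C(C)(C)O)c(O)c1C(=O)/C=C/c1ccc(O)cc1 | target

**Total step count:** 5
**Longest linear sequence:** 5 steps (1 → 3 → 5 → 6 → 8 → 10)

**Three steps most likely to fail**
1. **Step 4 (proposed new step).** Risks are 1,4-addition at C4, attack on the chelated acetyl group, Z→E isomerisation of the ring-opened enone, and cyclisation of the carbinol to the chromene on workup.
   - Fallback (known chemistry, different approach): start from commercial 2',4'-dihydroxy-6'-methoxyacetophenone. Iodinate at C3' with NIS, then run a Sonogashira coupling with 2-methylbut-3-yn-2-ol (Pd/Cu). Then do a Lindlar semihydrogenation (H2, Pd/CaCO3/Pb, quinoline) to give **8**, and continue with Step 5. The iodination regioselectivity (C3' versus C5') and benzofuran formation during the Sonogashira coupling would need to be checked.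
2. **Step 3.** The Fries rearrangement may give the C8 (para) acyl regioisomer, or demethylation may occur.
   - Fallback: build the acyl group on the symmetric phloroglucinol core. Make 6-acetyl-5,7-dihydroxycoumarin by Pechmann condensation of 2,4,6-trihydroxyacetophenone with malic acid/H2SO4, and separate it from the 8-acetyl isomer. Then methylate selectively at the more acidic, non-chelated 7-OH, and continue with Step 4.
3. **Step 5.** Claisen–Schmidt condensation on a polyphenolic substrate can give low yields, with a risk of flavanone or chromene formation.
   - Fallback: condense with 4-allyloxybenzaldehyde (LiOH, MeOH), then remove the allyl group under neutral conditions (Pd(PPh3)4, PhSiH3), which avoids acid.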